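## The problem

Broussoflavonol G is an achiral flavonol. Ring A and the pyranone ring C form a chromen-4-one, ring B sits on C2, and there is no stereocentre, so nothing has to be set or relayed stereochemically. The difficulty is regiochemical: three 3-methylbut-2-enyl (prenyl) groups stand on carbon. One is at C8 of the phloroglucinol-type ring A. Two are side by side at C2' and C3' of the catechol ring B, with C2' wedged between C1' and C3'. Direct C-prenylation of such rings gives O/C, C6/C8 and linear/branched mixtures, and a halogen handle cannot be introduced electrophilically once a prenyl alkene is present. The five hydroxyls (3, 5, 7, 4', 5') must be told apart. At the end the 7-OH/C8-prenyl and 4'-OH/C3'-prenyl pairs are prone to acid-catalysed closure to chromans, the catechol and the enolic 3-hydroxyl oxidise easily in base, and the alkenes rule out hydrogenolysis and electrophilic oxidants. What opens a short route is positional. C8 is para to O5 with the unsubstituted C6 between them, and C2' is para to O5' with the unsubstituted C6' between them. A prenyl group parked on either oxygen can therefore reach its carbon by two consecutive [3,3] shifts that return the linear chain. O5 lies beside the C4 carbonyl and O5' beside O4', so each ether oxygen has a second donor with which to hold a Lewis acid. The third prenyl group, at C3', is ortho to O4' and within reach of a single [3,3] shift of a 1,1-dimethylallyl ether.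

## Retrosynthesis

**Unmasking (23 from 22).** The last cut removes three methoxymethyl (MOM) acetals from O3, O7 and O4' of 22. MOM is chosen because it survives hydroxide, alkaline peroxide, carbonate alkylations and a mild Lewis acid at about 100 °C. Benzyl would need hydrogenolysis, silyl ethers would not survive KOH, and methyl ethers would need a boron halide. The forward step must cleave acetals faster than the prenyl alkenes are protonated.

**Twin relay (22 from 16).** The C8–CH2 and C2'–CH2 bonds are cut and both prenyl groups are returned to the para oxygens, O5 and O5', giving the bis(prenyl ether) 16. Cross-coupling at the same two bonds would need halides at two crowded carbons and brings the α/γ question of allyl metals; Friedel–Crafts prenylation is unselective. The sigmatropic cut turns two difficult C–C bonds into two phenol O-alkylations and needs no reagent. Forward, each ether passes through an ortho-dienone and a para-dienone (17, 18, then phenol 19; 20, 21, then 22). Each Cope shift must outrun enolisation of its ortho-dienone, and ring B must respond to the same catalyst as ring A.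

**Ring C (16 from 15 from 13).** The 3-O-MOM group of 16 is removed to give flavonol 15, whose O1–C2 and C3–O bonds are cut back to 2'-hydroxychalcone 13 (Algar–Flynn–Oyamada oxidation, via dihydroflavonol 14). This takes ring C and the C3 oxygen in one operation. A Baker–Venkataraman route would need a separate C3 oxidation in the presence of five alkenes. The 3-hydroxyl is capped so that it cannot form a 3-hydroxy-4-keto chelate with the lanthanide.

**Chalcone (13 from 4 and 12).** The Cα=Cβ bond is cut (Claisen–Schmidt) into acetophenone 4 and aldehyde 12, two fragments of similar size. Both prenyl ethers are already in place on the fragments. In a finished flavonol O5 is hydrogen-bonded to the carbonyl and alkylates sluggishly, whereas on each fragment the oxygen concerned is the only accessible phenol.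

**Ring A ketone (4 from 2 from 1).** The O6–prenyl bond of 4 is cut to 2 and prenyl bromide 3, and the O4–MOM bond of 2 is cut to 2,4,6-trihydroxyacetophenone 1. The order follows intrinsic reactivity: the unchelated 4-hydroxyl reacts first, then one of the two chelated hydroxyls, and the last one stays free for ring closure.

**Ring B aldehyde (12 from 11, 9, 8, 7, 5 and 6).** The MOM group of 12 is removed to phenol 11. The C3–prenyl bond of 11 is cut by a retro-Claisen shift (through dienone 10) to the 1,1-dimethylallyl ether 9, which comes from alkyne 8 by semihydrogenation. Alkyne 8 arises from 7 and 3, and 7 from 3,4-dihydroxybenzaldehyde 5 and 3-chloro-3-methylbut-1-yne 6. The tertiary ether is used because it shifts far below the temperature at which the primary prenyl ether moves, and it gives the linear C-prenyl group without an allyl metal. Regiochemistry rests on the higher acidity of the 4-hydroxyl of 5.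

## Roads not taken

**Alternative 1:** The cut is the C3–C4 bond of ring C. The target is traced to dihydroflavonol A1 and on to the ether-linked dialdehyde A2, in which the ring A salicylaldehyde oxygen carries an α-aryl acetaldehyde. In the forward step a thiazolium-derived carbene turns the aromatic formyl group into an acyl anion equivalent that adds to the aliphatic aldehyde and closes ring C as the 3-hydroxychroman-4-one A1. Dehydrogenation and deprotection would follow.
- Merits: ring C closes under near-neutral conditions, the C3 oxygen arrives with the ring, and the five-membered (aurone) diversion of alkaline peroxide cannot occur. In this respect it is better than step 9 of the chosen route.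
- Weak points: it spends its key step on the part of the molecule that is easy, and all three C-prenyl groups must still be placed on the fragments beforehand. A2 is an α-aryloxy aldehyde prone to enolisation and phenoxide elimination. In an aldehyde–aldehyde benzoin the hindered, electron-rich aromatic aldehyde is the slower partner for the carbene, so the isomeric ketol and homo-coupling compete. A1 needs a further oxidation.
- Comparison: the chosen plan answers with a key step that places two of the three prenyl groups at once.

**Alternative 2:** The cut removes both carbon substituents of ring B (C2'–CH2 and C3'–CH2) to reveal an aryne. Fluoride would release it from the ortho-silyl aryl triflate A4, and a palladium catalyst would add two allyl groups, one from an allyl halide and one from an allylstannane, to give diallyl arene A3.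
- Merits: both vicinal C–C bonds form in one step by a reaction type known for arynes, and because the two groups are identical there is no regiochemical question. For ring B this is on firmer mechanistic ground than the ring B half of step 11.
- Weak points: allyl is not prenyl, so two cross-metatheses must add the gem-dimethyl termini. A4 is pentasubstituted, with silicon and triflate between an acetal and an acetal ether, and needs several steps of its own. The dioxolane must later be removed beside MOM groups. Ring A still needs its own C8 answer, most likely the ring A relay used here.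
- Comparison: the chosen plan is shorter by at least half a dozen steps and holds a cross-coupling fallback for ring B in reserve.

**Alternative 3:** The cut takes ring B apart at C1'–C2' and C3'–C4'. 2-Pyrone A7 would add across the symmetric diprenylacetylene A6 and the bridged adduct would lose its lactone bridge to give benzoate A5.
- Merits: ring B is born with both prenyl groups, the symmetric alkyne removes any regiochemical question, and the approach is convergent. In those respects it matches the chosen plan.
- Weak points: an unactivated dialkyl alkyne and an alkoxy-rich pyrone need forcing temperatures. The trisubstituted alkenes of A6 are rival dienophiles, and its skipped enyne methylenes can isomerise. A7 needs a multi-step preparation. A5 needs redox adjustment to the aldehyde. Ring A is left unaddressed.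
- Comparison: the conceptual risk is similar, but the chosen plan has fewer steps and runs its key step at mild temperature.

Key step: step 11

## Route

Assumption: in step 11 ring A, whose ether oxygen shares the metal with the C4 carbonyl, is taken to rearrange before ring B; the reverse order would end at the same product 22. Dienones 10, 17, 18, 20 and 21 and dihydroflavonol 14 are racemic.

Step 1
Reactants: 1 2,4,6-trihydroxyacetophenone
Product: 2 1-[2,6-dihydroxy-4-(methoxymethoxy)phenyl]ethanone
Conditions: MOMCl (1.0 equiv), i-Pr2NEt, THF, 0 °C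
Reagents that add atoms: chloromethyl methyl ether (MOMCl), COCCl
Why: Selective O-alkylation (acetal formation): the 4-hydroxyl is the only one not hydrogen-bonded to the acetyl group and is the most acidic, so one equivalent of electrophile should take it first; the bis-ether is separable.

Step 2
Reactants: 2 1-[2,6-dihydroxy-4-(methoxymethoxy)phenyl]ethanone; 3 prenyl bromide
Product: 4 1-[2-hydroxy-4-(methoxymethoxy)-6-(3-methylbut-2-enyloxy)phenyl]ethanone
Conditions: K2CO3, acetone, reflux
Reagents that add atoms: none
Why: Williamson etherification; once one chelated hydroxyl is alkylated the other is locked in a strong hydrogen bond to the carbonyl and resists a second alkylation, and carbonate in acetone favours O- over C-prenylation.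

Step 3
Reactants: 5 3,4-dihydroxybenzaldehyde; 6 3-chloro-3-methylbut-1-yne
Product: 7 3-hydroxy-4-(2-methylbut-3-yn-2-yloxy)benzaldehyde
Conditions: CuCl2·2H2O (1 mol %), DBU (1.05 equiv), MeCN, 0 °C
Reagents that add atoms: none
Why: Copper-catalysed propargylic etherification of a phenol with a tertiary propargylic chloride; one equivalent of amidine base ionises only the 4-hydroxyl, which is para to the formyl group and several pKa units more acidic than the 3-hydroxyl.

Step 4
Reactants: 7 3-hydroxy-4-(2-methylbut-3-yn-2-yloxy)benzaldehyde; 3 prenyl bromide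
Product: 8 3-(3-methylbut-2-enyloxy)-4-(2-methylbut-3-yn-2-yloxy)benzaldehyde
Conditions: K2CO3, DMF, rt
Reagents that add atoms: none
Why: Williamson etherification of the remaining phenol; carbonate does not deprotonate the alkyne and the tertiary propargyl ether is stable at room temperature.

Step 5
Reactants: 8 3-(3-methylbut-2-enyloxy)-4-(2-methylbut-3-yn-2-yloxy)benzaldehyde
Product: 9 4-(2-methylbut-3-en-2-yloxy)-3-(3-methylbut-2-enyloxy)benzaldehyde
Conditions: H2 (1 atm), Pd/CaCO3 poisoned with Pb(OAc)2 (Lindlar catalyst), quinoline, EtOAc, rt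
Reagents that add atoms: none
Why: Lindlar semihydrogenation of a terminal alkyne; the poisoned catalyst should leave the trisubstituted alkene, the aldehyde and the allylic ethers untouched.

Step 6
Reactants: 9 4-(2-methylbut-3-en-2-yloxy)-3-(3-methylbut-2-enyloxy)benzaldehyde
Product: 11 4-hydroxy-3-(3-methylbut-2-enyl)-5-(3-methylbut-2-enyloxy)benzaldehyde, via ortho-dienone 10 (not isolated)
Conditions: N,N-diethylaniline, 130 °C
Reagents that add atoms: none
Why: Aromatic Claisen rearrangement; the tertiary 1,1-dimethylallyl ether shifts far below the temperature the primary prenyl ether needs, C5 is the only open ortho carbon, and allylic inversion gives the linear prenyl group before dienone 10 enolises.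

Step 7
Reactants: 11 4-hydroxy-3-(3-methylbut-2-enyl)-5-(3-methylbut-2-enyloxy)benzaldehyde
Product: 12 4-(methoxymethoxy)-3-(3-methylbut-2-enyl)-5-(3-methylbut-2-enyloxy)benzaldehyde
Conditions: MOMCl, i-Pr2NEt, CH2Cl2, 0 °C to rt
Reagents that add atoms: chloromethyl methyl ether (MOMCl), COCCl
Why: MOM acetal formation on a phenol made acidic by the para formyl group; the small electrophile tolerates the two ortho substituents.

Step 8
Reactants: 4 1-[2-hydroxy-4-(methoxymethoxy)-6-(3-methylbut-2-enyloxy)phenyl]ethanone; 12 4-(methoxymethoxy)-3-(3-methylbut-2-enyl)-5-(3-methylbut-2-enyloxy)benzaldehyde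
Product: 13 (E)-1-[2-hydroxy-4-(methoxymethoxy)-6-(3-methylbut-2-enyloxy)phenyl]-3-[4-(methoxymethoxy)-3-(3-methylbut-2-enyl)-5-(3-methylbut-2-enyloxy)phenyl]prop-2-en-1-one
Conditions: KOH, EtOH/H2O, rt
Reagents that add atoms: none
Why: Claisen–Schmidt condensation; the aldehyde has no α-hydrogen, the ketone enolises only at its methyl group, and E1cB dehydration gives the E-enone; MOM and prenyl ethers are stable to hydroxide.

Step 9
Reactants: 13 (E)-1-[2-hydroxy-4-(methoxymethoxy)-6-(3-methylbut-2-enyloxy)phenyl]-3-[4-(methoxymethoxy)-3-(3-methylbut-2-enyl)-5-(3-methylbut-2-enyloxy)phenyl]prop-2-en-1-one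
Product: 15 3-hydroxy-7-(methoxymethoxy)-2-[4-(methoxymethoxy)-3-(3-methylbut-2-enyl)-5-(3-methylbut-2-enyloxy)phenyl]-5-(3-methylbut-2-enyloxy)chromen-4-one, via trans-dihydroflavonol 14 (not isolated)
Conditions: 30% aq. H2O2, NaOH, MeOH, 0 °C to rt
Reagents that add atoms: hydrogen peroxide, OO
Why: Algar–Flynn–Oyamada oxidation; hydroperoxide adds to the enone, the 2'-phenoxide closes ring C in the six-membered mode to trans-dihydroflavonol 14, and further oxidation gives the flavonol; the nucleophilic oxidant does not epoxidise the electron-rich prenyl alkenes, and low temperature disfavours five-membered closure.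

Step 10
Reactants: 15 3-hydroxy-7-(methoxymethoxy)-2-[4-(methoxymethoxy)-3-(3-methylbut-2-enyl)-5-(3-methylbut-2-enyloxy)phenyl]-5-(3-methylbut-2-enyloxy)chromen-4-one
Product: 16 3,7-bis(methoxymethoxy)-2-[4-(methoxymethoxy)-3-(3-methylbut-2-enyl)-5-(3-methylbut-2-enyloxy)phenyl]-5-(3-methylbut-2-enyloxy)chromen-4-one
Conditions: MOMCl, i-Pr2NEt, CH2Cl2, 0 °C to rt
Reagents that add atoms: chloromethyl methyl ether (MOMCl), COCCl
Why: MOM acetal formation on the 3-hydroxyl; capping it removes the 3-hydroxy-4-keto chelate that would otherwise hold the europium catalyst away from O5.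

Step 11
Reactants: 16 3,7-bis(methoxymethoxy)-2-[4-(methoxymethoxy)-3-(3-methylbut-2-enyl)-5-(3-methylbut-2-enyloxy)phenyl]-5-(3-methylbut-2-enyloxy)chromen-4-one
Product: 22 3,7,4'-tris-O-methoxymethyl Broussoflavonol G, via ring A ortho-dienone 17 (not isolated), via ring A para-dienone 18 (not isolated), via 8-prenyl 5-hydroxy flavone 19 (not isolated), via ring B ortho-dienone 20 (not isolated), via ring B para-dienone 21 (not isolated)
Conditions: Eu(fod)3 [tris(6,6,7,7,8,8,8-heptafluoro-2,2-dimethyloctane-3,5-dionato)europium] (0.5 equiv), NaHCO3, PhCl, 85 °C, then 120 °C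
Reagents that add atoms: none
Why: Proposed new method: Eu(fod)3 is expected to bind O5 together with the C4 carbonyl, and O5' together with the 4'-acetal oxygens, polarising each O–CH2 bond and lowering the barrier of the first [3,3] (aromatic Claisen) shift, which places a 1,1-dimethylallyl group on C6 (17) and later on C6' (20). A second [3,3] (Cope) shift within each dienone carries the group to C8 (18) and to C2' (21) with a second allylic inversion, so the linear prenyl chain is restored, and enolisation gives phenols 19 and 22. The closest known reactions are the Eu(fod)3-catalysed Claisen–Cope rearrangement of 5-O-prenyl flavonoids to 8-prenyl flavonoids and thermal para-Claisen shifts of aryl prenyl ethers with a free ortho carbon; new here are a lanthanide-catalysed relay at a catechol-type ether without a carbonyl anchor and two relays in one operation. No ring is closed and no stereocentre remains, since the sp3 carbons of 17, 18, 20 and 21 are transient. The selectivity needed is Cope shift over enolisation of each ortho-dienone; the strained quaternary allyl group, an aprotic medium holding only insoluble NaHCO3, and metal binding of the dienone carbonyl should secure it. At ring B a first shift to the substituted C4' is harmless, because that blocked dienone can only revert or relay to the same C2'. C8 and C2' are the only para carbons, so the only isomeric by-products possible are the C6 and C6' tert-allyl phenols.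

Step 12
Reactants: 22 3,7,4'-tris-O-methoxymethyl Broussoflavonol G
Product: 23 Broussoflavonol G
Conditions: 3 M aq. HCl, MeOH, 40 °C
Reagents that add atoms: none
Why: Acid-catalysed acetal methanolysis, which transfers the three methoxymethyl groups to methanol; dilute acid and mild temperature are chosen so that the acetals should cleave faster than the prenyl alkenes are protonated.

## Compound list

1 | 2,4,6-trihydroxyacetophenone | CC(=O)c1c(O)cc(O)cc1O | starting material
2 | 1-[2,6-dihydroxy-4-(methoxymethoxy)phenyl]ethanone | CC(=O)c1c(O)cc(OCOC)cc1O | intermediate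
3 | prenyl bromide (1-bromo-3-methylbut-2-ene) | CC(C)=CCBr | starting material
4 | 1-[2-hydroxy-4-(methoxymethoxy)-6-(3-methylbut-2-enyloxy)phenyl]ethanone | CC(=O)c1c(O)cc(OCOC)cc1OCC=C(C)C | intermediate
5 | 3,4-dihydroxybenzaldehyde | O=Cc1ccc(O)c(O)c1 | starting material
6 | 3-chloro-3-methylbut-1-yne | CC(C)(Cl)C#C | starting material
7 | 3-hydroxy-4-(2-methylbut-3-yn-2-yloxy)benzaldehyde | O=Cc1ccc(OC(C)(C)C#C)c(O)c1 | intermediate
8 | 3-(3-methylbut-2-enyloxy)-4-(2-methylbut-3-yn-2-yloxy)benzaldehyde | O=Cc1ccc(OC(C)(C)C#C)c(OCC=C(C)C)c1 | intermediate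
9 | 4-(2-methylbut-3-en-2-yloxy)-3-(3-methylbut-2-enyloxy)benzaldehyde | O=Cc1ccc(OC(C)(C)C=C)c(OCC=C(C)C)c1 | intermediate
10 | 3-(3-methylbut-2-enyl)-5-(3-methylbut-2-enyloxy)-4-oxocyclohexa-1,5-diene-1-carbaldehyde (racemic) | O=CC1=CC(CC=C(C)C)C(=O)C(OCC=C(C)C)=C1 | intermediate (not isolated)
11 | 4-hydroxy-3-(3-methylbut-2-enyl)-5-(3-methylbut-2-enyloxy)benzaldehyde | O=Cc1cc(CC=C(C)C)c(O)c(OCC=C(C)C)c1 | intermediate
12 | 4-(methoxymethoxy)-3-(3-methylbut-2-enyl)-5-(3-methylbut-2-enyloxy)benzaldehyde | O=Cc1cc(CC=C(C)C)c(OCOC)c(OCC=C(C)C)c1 | intermediate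
13 | (E)-1-[2-hydroxy-4-(methoxymethoxy)-6-(3-methylbut-2-enyloxy)phenyl]-3-[4-(methoxymethoxy)-3-(3-methylbut-2-enyl)-5-(3-methylbut-2-enyloxy)phenyl]prop-2-en-1-one | COCOc1cc(O)c(C(=O)/C=C/c2cc(CC=C(C)C)c(OCOC)c(OCC=C(C)C)c2)c(OCC=C(C)C)c1 | intermediate
14 | (2R*,3R*)-3-hydroxy-7-(methoxymethoxy)-2-[4-(methoxymethoxy)-3-(3-methylbut-2-enyl)-5-(3-methylbut-2-enyloxy)phenyl]-5-(3-methylbut-2-enyloxy)chroman-4-one (racemic trans, one enantiomer drawn) | CC(C)=CCc1cc([C@@H]2[C@H](C(=O)c3c(OCC=C(C)C)cc(OCOC)cc3O2)O)cc(OCC=C(C)C)c1OCOC | intermediate (not isolated)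
15 | 3-hydroxy-7-(methoxymethoxy)-2-[4-(methoxymethoxy)-3-(3-methylbut-2-enyl)-5-(3-methylbut-2-enyloxy)phenyl]-5-(3-methylbut-2-enyloxy)chromen-4-one | CC(C)=CCOc1cc(OCOC)cc2oc(-c3cc(CC=C(C)C)c(OCOC)c(OCC=C(C)C)c3)c(O)c(=O)c12 | intermediate
16 | 3,7-bis(methoxymethoxy)-2-[4-(methoxymethoxy)-3-(3-methylbut-2-enyl)-5-(3-methylbut-2-enyloxy)phenyl]-5-(3-methylbut-2-enyloxy)chromen-4-one | CC(C)=CCOc1cc(OCOC)cc2oc(-c3cc(CC=C(C)C)c(OCOC)c(OCC=C(C)C)c3)c(OCOC)c(=O)c12 | intermediate
17 | 3,7-bis(methoxymethoxy)-2-[4-(methoxymethoxy)-3-(3-methylbut-2-enyl)-5-(3-methylbut-2-enyloxy)phenyl]-6-(2-methylbut-3-en-2-yl)-6H-chromene-4,5-dione (racemic) | C=CC(C)(C)C1C(=O)C2=C(C=C1OCOC)OC(c1cc(CC=C(C)C)c(OCOC)c(OCC=C(C)C)c1)=C(OCOC)C2=O | intermediate (not isolated)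
18 | 3,7-bis(methoxymethoxy)-2-[4-(methoxymethoxy)-3-(3-methylbut-2-enyl)-5-(3-methylbut-2-enyloxy)phenyl]-8-(3-methylbut-2-enyl)-8H-chromene-4,5-dione (racemic) | CC(C)=CCC1C(OCOC)=CC(=O)C2=C1OC(c1cc(CC=C(C)C)c(OCOC)c(OCC=C(C)C)c1)=C(OCOC)C2=O | intermediate (not isolated)
19 | 5-hydroxy-3,7-bis(methoxymethoxy)-2-[4-(methoxymethoxy)-3-(3-methylbut-2-enyl)-5-(3-methylbut-2-enyloxy)phenyl]-8-(3-methylbut-2-enyl)chromen-4-one | CC(C)=CCc1c(OCOC)cc(O)c2c(=O)c(OCOC)c(-c3cc(CC=C(C)C)c(OCOC)c(OCC=C(C)C)c3)oc12 | intermediate (not isolated)
20 | 5-hydroxy-3,7-bis(methoxymethoxy)-2-[4-(methoxymethoxy)-6-(2-methylbut-3-en-2-yl)-3-(3-methylbut-2-enyl)-5-oxocyclohexa-1,3-dien-1-yl]-8-(3-methylbut-2-enyl)chromen-4-one (racemic) | CC(C)=CCc1c(OCOC)cc(O)c2c(=O)c(OCOC)c(C3=CC(CC=C(C)C)=C(OCOC)C(=O)C3C(C)(C)C=C)oc12 | intermediate (not isolated)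
21 | 5-hydroxy-3,7-bis(methoxymethoxy)-2-[4-(methoxymethoxy)-5,6-bis(3-methylbut-2-enyl)-3-oxocyclohexa-1,4-dien-1-yl]-8-(3-methylbut-2-enyl)chromen-4-one (racemic) | CC(C)=CCc1c(OCOC)cc(O)c2c(=O)c(OCOC)c(C3=CC(=O)C(OCOC)=C(CC=C(C)C)C3CC=C(C)C)oc12 | intermediate (not isolated)
22 | 3,7,4'-tris-O-methoxymethyl Broussoflavonol G: 5-hydroxy-2-[5-hydroxy-4-(methoxymethoxy)-2,3-bis(3-methylbut-2-enyl)phenyl]-3,7-bis(methoxymethoxy)-8-(3-methylbut-2-enyl)chromen-4-one | CC(C)=CCc1c(-c2oc3c(CC=C(C)C)c(OCOC)cc(O)c3c(=O)c2OCOC)cc(O)c(OCOC)c1CC=C(C)C | intermediate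
23 | Broussoflavonol G: 2-[4,5-dihydroxy-2,3-bis(3-methylbut-2-enyl)phenyl]-3,5,7-trihydroxy-8-(3-methylbut-2-enyl)chromen-4-one | CC(C)=CCc1c(-c2oc3c(CC=C(C)C)c(O)cc(O)c3c(=O)c2O)cc(O)c(O)c1CC=C(C)C | target

## Step count and least certain steps

Total: 12 steps. Longest linear sequence: 10 steps (steps 3–12, from 5). The ring A branch (steps 1 and 2) joins at step 8.

**Step 11 (key step, proposed new method).**
- What may go wrong: stalling or leakage of the ring B relay. The catechol-type ether has no carbonyl partner and may bind the metal too weakly once the peri-hydroxy ketone of 19 competes for it (sequestration of the catalyst). Enolisation of dienone 20 may outrun the Cope shift toward the flanked C2', ending at the C6' tert-allyl phenol. Lewis-acid-induced loss of the prenyl group from oxygen is a third leak. At ring A the same enolisation of 17 is a known minor channel.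
- Fallback (known chemistry, sets out from acetophenone 4, returns at 23): ring B is built with both prenyl groups by cross-coupling and only the documented ring A relay is kept.
  - The known bromophenol 2,3-dibromo-4,5-dihydroxybenzaldehyde F1 (purchased, or made from vanillin by two brominations and demethylation) is protected with MOMCl/i-Pr2NEt to 2,3-dibromo-4,5-bis(methoxymethoxy)benzaldehyde F2.
  - Twofold Stille coupling with tributyl(3-methylbut-2-enyl)stannane (Pd(PPh3)4, DMF, 100 °C) should give 4,5-bis(methoxymethoxy)-2,3-bis(3-methylbut-2-enyl)benzaldehyde F3.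
  - Claisen–Schmidt condensation of F3 with 4 gives the chalcone (E)-3-[4,5-bis(methoxymethoxy)-2,3-bis(3-methylbut-2-enyl)phenyl]-1-[2-hydroxy-4-(methoxymethoxy)-6-(3-methylbut-2-enyloxy)phenyl]prop-2-en-1-one F4.
  - Algar–Flynn–Oyamada oxidation gives the flavonol 2-[4,5-bis(methoxymethoxy)-2,3-bis(3-methylbut-2-enyl)phenyl]-3-hydroxy-7-(methoxymethoxy)-5-(3-methylbut-2-enyloxy)chromen-4-one F5, and MOM protection gives its 3-O-methoxymethyl ether F6.
  - The Eu(fod)3-catalysed Claisen–Cope rearrangement of the 5-O-prenyl ether alone (the documented substrate class) should give 3,7,4',5'-tetrakis-O-methoxymethyl Broussoflavonol G F7, and acidic methanolysis then gives 23.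

**Step 12.**
- What may go wrong: acid-catalysed addition of the freed 7- and 4'-hydroxyls across the neighbouring prenyl alkenes (chroman closure) competing with acetal cleavage.
- Fallback (sets out from 22, returns at 23): the acetals are exchanged for silyl ethers under buffered aprotic conditions, so that no phenol is free while acid is present. TMSOTf with 2,2'-bipyridyl in CH2Cl2 at 0 °C converts the three aryl MOM ethers into aryl trimethylsilyl ethers and silylates the two free phenols, giving 3,5,7,4',5'-pentakis-O-trimethylsilyl Broussoflavonol G F8. Neutral aqueous methanol then hydrolyses F8 to 23.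

**Step 9.**
- What may go wrong: diversion of ring closure into the five-membered mode (aurone formation), which a 6'-alkoxy group on the chalcone favours, and retro-aldol cleavage in the alkaline medium.
- Fallback (sets out from 13, returns at 15): ring closure is separated from C3 oxidation.
  - NaOAc in refluxing EtOH cyclises 13 to the flavanone 7-(methoxymethoxy)-2-[4-(methoxymethoxy)-3-(3-methylbut-2-enyl)-5-(3-methylbut-2-enyloxy)phenyl]-5-(3-methylbut-2-enyloxy)chroman-4-one F9.
  - 2-Iodoxybenzoic acid in DMSO at 80 °C dehydrogenates it to the flavone 7-(methoxymethoxy)-2-[4-(methoxymethoxy)-3-(3-methylbut-2-enyl)-5-(3-methylbut-2-enyloxy)phenyl]-5-(3-methylbut-2-enyloxy)chromen-4-one F10.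
  - C3 lithiation (LDA, THF, −78 °C) and trapping with B(OMe)3 gives the dimethyl flavon-3-ylboronate F11, which is not isolated; NaOH/H2O2 oxidises it to 15.

**Step 3.**
- What may go wrong: alkylation at O3 or at both oxygens, and binding or reduction of the copper catalyst by the free catechol.
- Fallback (sets out from 5, returns at 8): a temporary group keeps the catechol away from the copper step.
  - Allyl bromide with NaHCO3/NaI in DMF at 40 °C, a documented 4-O-selective alkylation of 5, gives 4-(allyloxy)-3-hydroxybenzaldehyde F12.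
  - Prenyl bromide 3 with K2CO3 gives 4-(allyloxy)-3-(3-methylbut-2-enyloxy)benzaldehyde F13.
  - Pd(PPh3)4 with morpholine removes the unsubstituted allyl group faster than the prenyl group and gives 4-hydroxy-3-(3-methylbut-2-enyloxy)benzaldehyde F14.
  - This monophenol is etherified with 6 under the conditions of step 3 to give 8.

## Further compounds

F1 | step 11 | 2,3-dibromo-4,5-dihydroxybenzaldehyde | O=Cc1cc(O)c(O)c(Br)c1Br
F2 | step 11 | 2,3-dibromo-4,5-bis(methoxymethoxy)benzaldehyde | O=Cc1cc(OCOC)c(OCOC)c(Br)c1Br
F3 | step 11 | 4,5-bis(methoxymethoxy)-2,3-bis(3-methylbut-2-enyl)benzaldehyde | O=Cc1cc(OCOC)c(OCOC)c(CC=C(C)C)c1CC=C(C)C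
F4 | step 11 | (E)-3-[4,5-bis(methoxymethoxy)-2,3-bis(3-methylbut-2-enyl)phenyl]-1-[2-hydroxy-4-(methoxymethoxy)-6-(3-methylbut-2-enyloxy)phenyl]prop-2-en-1-one | COCOc1cc(O)c(C(=O)/C=C/c2cc(OCOC)c(OCOC)c(CC=C(C)C)c2CC=C(C)C)c(OCC=C(C)C)c1
F5 | step 11 | 2-[4,5-bis(methoxymethoxy)-2,3-bis(3-methylbut-2-enyl)phenyl]-3-hydroxy-7-(methoxymethoxy)-5-(3-methylbut-2-enyloxy)chromen-4-one | CC(C)=CCOc1cc(OCOC)cc2oc(-c3cc(OCOC)c(OCOC)c(CC=C(C)C)c3CC=C(C)C)c(O)c(=O)c12
F6 | step 11 | 2-[4,5-bis(methoxymethoxy)-2,3-bis(3-methylbut-2-enyl)phenyl]-3,7-bis(methoxymethoxy)-5-(3-methylbut-2-enyloxy)chromen-4-one | CC(C)=CCOc1cc(OCOC)cc2oc(-c3cc(OCOC)c(OCOC)c(CC=C(C)C)c3CC=C(C)C)c(OCOC)c(=O)c12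
F7 | step 11 | 3,7,4',5'-tetrakis-O-methoxymethyl Broussoflavonol G | CC(C)=CCc1c(-c2oc3c(CC=C(C)C)c(OCOC)cc(O)c3c(=O)c2OCOC)cc(OCOC)c(OCOC)c1CC=C(C)C
F8 | step 12 | 3,5,7,4',5'-pentakis-O-trimethylsilyl Broussoflavonol G | CC(C)=CCc1c(-c2oc3c(CC=C(C)C)c(O[Si](C)(C)C)cc(O[Si](C)(C)C)c3c(=O)c2O[Si](C)(C)C)cc(O[Si](C)(C)C)c(O[Si](C)(C)C)c1CC=C(C)C
F9 | step 9 | 7-(methoxymethoxy)-2-[4-(methoxymethoxy)-3-(3-methylbut-2-enyl)-5-(3-methylbut-2-enyloxy)phenyl]-5-(3-methylbut-2-enyloxy)chroman-4-one (racemic, one enantiomer drawn) | CC(C)=CCOc1cc(OCOC)cc2c1C(=O)C[C@@H](c1cc(CC=C(C)C)c(OCOC)c(OCC=C(C)C)c1)O2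
F10 | step 9 | 7-(methoxymethoxy)-2-[4-(methoxymethoxy)-3-(3-methylbut-2-enyl)-5-(3-methylbut-2-enyloxy)phenyl]-5-(3-methylbut-2-enyloxy)chromen-4-one | CC(C)=CCOc1cc(OCOC)cc2oc(-c3cc(CC=C(C)C)c(OCOC)c(OCC=C(C)C)c3)cc(=O)c12
F11 | step 9 | dimethyl [7-(methoxymethoxy)-2-[4-(methoxymethoxy)-3-(3-methylbut-2-enyl)-5-(3-methylbut-2-enyloxy)phenyl]-5-(3-methylbut-2-enyloxy)-4-oxochromen-3-yl]boronate | CC(C)=CCOc1cc(OCOC)cc2oc(-c3cc(CC=C(C)C)c(OCOC)c(OCC=C(C)C)c3)c(B(OC)OC)c(=O)c12
F12 | step 3 | 4-(allyloxy)-3-hydroxybenzaldehyde | C=CCOc1ccc(C=O)cc1O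
F13 | step 3 | 4-(allyloxy)-3-(3-methylbut-2-enyloxy)benzaldehyde | C=CCOc1ccc(C=O)cc1OCC=C(C)C
F14 | step 3 | 4-hydroxy-3-(3-methylbut-2-enyloxy)benzaldehyde | CC(C)=CCOc1cc(C=O)ccc1O
A1 | alternative 1 | (2R*,3R*)-2-[4,5-bis(methoxymethoxy)-2,3-bis(3-methylbut-2-enyl)phenyl]-3-hydroxy-5,7-bis(methoxymethoxy)-8-(3-methylbut-2-enyl)chroman-4-one (racemic trans, one enantiomer drawn) | CC(C)=CCc1c(CC=C(C)C)c(OCOC)c(OCOC)cc1[C@@H]1[C@@H](O)C(=O)c2c(OCOC)cc(OCOC)c(CC=C(C)C)c2O1
A2 | alternative 1 | 2-[1-[4,5-bis(methoxymethoxy)-2,3-bis(3-methylbut-2-enyl)phenyl]-2-oxoethoxy]-4,6-bis(methoxymethoxy)-3-(3-methylbut-2-enyl)benzaldehyde (racemic) | O=CC(Oc1c(CC=C(C)C)c(OCOC)cc(OCOC)c1C=O)c1cc(OCOC)c(OCOC)c(CC=C(C)C)c1CC=C(C)C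
A3 | alternative 2 | 2-[2,3-diallyl-4,5-bis(methoxymethoxy)phenyl]-1,3-dioxolane | COCOc1cc(C2OCCO2)c(CC=C)c(CC=C)c1OCOC
A4 | alternative 2 | 6-(1,3-dioxolan-2-yl)-3,4-bis(methoxymethoxy)-2-(trimethylsilyl)phenyl trifluoromethanesulfonate | COCOc1cc(C2OCCO2)c(OS(=O)(=O)C(F)(F)F)c([Si](C)(C)C)c1OCOC
A5 | alternative 3 | methyl 4,5-bis(methoxymethoxy)-2,3-bis(3-methylbut-2-enyl)benzoate | COC(=O)c1cc(OCOC)c(OCOC)c(CC=C(C)C)c1CC=C(C)C
A6 | alternative 3 | 2,9-dimethyldeca-2,8-dien-5-yne | CC(C)=CCC#CCC=C(C)C
A7 | alternative 3 | methyl 4,5-bis(methoxymethoxy)-6-oxo-6H-pyran-2-carboxylate | COC(=O)c1cc(OCOC)c(OCOC)c(=O)o1
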